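A neighbour of this flask holds 0.20 M of starting material on the same recipe, and before I charge either I want to know which change is worth making.

    reagent in the reaction phase ⇌ reagent in the second phase, rate k1*([reagent in the reaction phase] - [reagent in the second phase]/K1) per volume of the first phase (K1 = 0.84, k1 = 0.14 min⁻¹)
    starting material + reagent in the reaction phase → target (k2 = 0.032 M⁻¹ min⁻¹)
    2 reagent in the reaction phase → homo dimer (k3 = 0.032 M⁻¹ min⁻¹)
    reagent in the reaction phase → decomposed reagent (k4 = 0.47 min⁻¹)

starting material 0.80 M; reagent in the second phase 1.50 equiv; time 15 min; volume of the second phase over the first 1.0

- where a step has two of a species, its rate is k times that concentration squared, and two are used at each turn
- in the second phase: reagent in the second phase; everything else is in the first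
- charges count per volume of the first phase; a concentration in a rate is the amount of a species over the volume of its own phase; every rate counts per litre of the first phase
- run time (flask): 15 min

1. how much target there is at 15 min, in percent of the starting material charged
2. the change that raises the amount of target at 15 min, in percent of the starting material charged most ("none" if none brings more than 2 percentage points) (amber / grey / none)
3. amount of target at 15 min, in percent of the starting material charged, after grey

- amber: doubling the transfer coefficient of step 1, all else as stated
- grey: doubling the amount of reagent in the second phase, all else as stated

A reagent molecule in the reaction phase can couple or decompose, and in this reckoning I set the homo dimer step aside. Dividing the coupling rate by the total of the two cancels [reagent in the reaction phase], and time goes with it. I hold [starting material] at its charge, which makes coupling pseudo-first-order in the reagent, and coupling at 0.0256 min⁻¹ is slower than decomposition at 0.47 min⁻¹. So coupling constant times [starting material], over that same term plus the decomposition constant, gives 5.17%: the coupling share, the selectivity between these two losses.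

The target is then this share times the reagent that has been consumed. Decomposition outruns transfer, so I let the second phase drain at 0.128 min⁻¹, which delivers 85.4% of the charge by 15 min. My reckoning gives 6.62%. In this reckoning grey leaves share and drain as they are and doubles the product, to 13.2%. Amber lifts delivery to 95.6%, worth 0.79 percentage points. Against the 2 points a change must beat, I choose grey.

The forecast says 6%, grey and 11.4%, holding that “the loss is nearly first order, doubling the charge nearly doubles the target”. My two target figures stand above its two.

The flask gives 5.94%, and grey wins with 5.4 points against 0.76 points for amber, reaching 11.4%. At 15.0 min this flask holds 0.900 M of decomposed reagent and 0.00894 M of homo dimer, and the dimer step makes no difference to the target. With starting material at 94.1% of its charge, target over target plus decomposed reagent in this flask reads 5.02%, beside the coupling share of 5.17%.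

For the neighbour, the coupling share falls to 1.34%, and the same delivery gives 1.72%. The simulated neighbour gives 1.59%.

All constants were set for the occasion; what happens was integrated by code.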